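A direct plan would make each benzoate ring on its own from methyl 2,4-dihydroxy-3,6-dimethylbenzoate A1 (Michael–Claisen ring synthesis, then aromatisation). It would turn the copies into an acyl donor such as 2,4-bis(benzyloxy)-3,6-dimethylbenzoic acid A2 and phenols such as allyl 4-hydroxy-2-methoxy-3,5,6-trimethylbenzoate A3, join the finished rings by two mixed-anhydride esterifications, and end with a global debenzylation. Its weakest steps would be:
- the relay of benzylation, O-methylation, ester cleavage, hydrogenolysis and re-esterification on every ring: about a dozen operations that form no bond of the skeleton and only tell 2-O from 4-O and acid from phenol;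
- the saponification of the 2,6-disubstituted methyl benzoates, which would need hot KOH in DMSO and would put electron-rich acids at risk of decarboxylation;
- the two transfers of a 2,6-disubstituted aroyl group to ortho-methylated phenols (for ring B a phenol between two methyl groups): the most hindered bond formations, placed last, under acidic activation, on the most valuable material.

**Plan of the new route**

In each of rings A, B and C the carboxyl carbon on C1 has a methyl group on C6, and C2–C5 carry oxygen on C2 and C4 with a methyl on C3. The unit C(=O)–C1–C6–CH3 is therefore a but-2-ynoate, and C2–C5 is the diene of a 2-methylcyclohexane-1,3-dione enol ether. The retrosynthesis cuts C1–C2 and C5–C6 of every ring, and only then the ester C–O bonds, which now lie between a phenol and the slim, linear but-2-ynoic acid. Forward, each ester is made first and its benzoyl ring is grown on it by Diels–Alder addition and loss of ethene (Alder–Rickert), in the order ring C, ring B, ring A. The diene decides OMe against OH, so no phenol is protected, no benzoate is saponified and no hindered aroyl group is transferred; one 4-methoxybenzyl ester is the only protecting group.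

Key step: step 9

Remark: the target has no stereocentre. Compounds 4, 11, 15 and 19 are racemic and lose their stereocentres in the next operation. 2-Methylcyclohexane-1,3-dione, but-2-ynoic acid and 4-methoxybenzyl alcohol are taken as commercial. The dienes 3, 5 and 7 are moisture-sensitive and would be used freshly distilled.

Step 1
Reactants: 1 2-methylcyclohexane-1,3-dione
Product: 2 3-methoxy-2-methylcyclohex-2-en-1-one
Conditions: HC(OMe)3 (1.5 equiv), TsOH·H2O (5 mol%), MeOH, reflux
Reagents that add atoms: trimethyl orthoformate, COC(OC)OC; methanol, CO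
Why: Acid-catalysed enol etherification of the largely enolised, symmetric cyclic 1,3-dione gives a single vinylogous ester, with the orthoformate taking up the water.

Step 2
Reactants: 2 3-methoxy-2-methylcyclohex-2-en-1-one
Product: 3 1-methoxy-2-methyl-3-(trimethylsilyloxy)cyclohexa-1,3-diene
Conditions: LiN(iPr)2 (1.1 equiv), THF, −78 °C; Me3SiCl (1.2 equiv), −78 °C → rt; non-aqueous work-up, distillation
Reagents that add atoms: chlorotrimethylsilane, C[Si](C)(C)Cl
Why: Kinetic deprotonation of a vinylogous ester occurs at the α'-carbon (Stork–Danheiser regiochemistry), and O-silylation of the cross-conjugated enolate gives the 1-methoxy-3-silyloxy diene.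

Step 3
Reactants: 2 3-methoxy-2-methylcyclohex-2-en-1-one
Product: 4 3-methoxy-2,6-dimethylcyclohex-2-en-1-one (racemic)
Conditions: LiN(iPr)2 (1.05 equiv), THF, −78 °C; MeI (1.5 equiv), −78 → 0 °C
Reagents that add atoms: iodomethane, CI
Why: Stork–Danheiser kinetic α'-alkylation of the vinylogous ester; the new stereocentre is racemic and becomes sp2 in step 4.

Step 4
Reactants: 4 3-methoxy-2,6-dimethylcyclohex-2-en-1-one
Product: 5 1-methoxy-2,4-dimethyl-3-(trimethylsilyloxy)cyclohexa-1,3-diene
Conditions: LiN(iPr)2 (1.1 equiv), THF, −78 °C; Me3SiCl (1.2 equiv), −78 °C → rt; non-aqueous work-up, distillation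
Reagents that add atoms: chlorotrimethylsilane, C[Si](C)(C)Cl
Why: Kinetic α'-enolisation and O-silylation as in step 2 give the diene that carries the future C5 methyl group of ring B on its nucleophilic terminus.

Step 5
Reactants: 1 2-methylcyclohexane-1,3-dione
Product: 7 2-methyl-1,3-bis(trimethylsilyloxy)cyclohexa-1,3-diene, via silyloxy enone 6 (not isolated)
Conditions: (Me3Si)2NH (0.6 equiv), imidazole (cat.), THF, reflux, then evaporation; LiN(iPr)2 (1.1 equiv), THF, −78 °C; Me3SiCl (1.2 equiv), −78 °C → rt; distillation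
Reagents that add atoms: hexamethyldisilazane, C[Si](C)(C)N[Si](C)(C)C; chlorotrimethylsilane, C[Si](C)(C)Cl
Why: O-silylation of the enol, then kinetic α'-enolisation and a second O-silylation, is the standard access to 1,3-bis(silyloxy)cyclohexa-1,3-dienes.

Step 6
Reactants: 8 but-2-ynoic acid; 9 4-methoxybenzyl alcohol
Product: 10 4-methoxybenzyl but-2-ynoate
Conditions: DCC (1.1 equiv), DMAP (5 mol%), CH2Cl2, 0 °C → rt
Reagents that add atoms: none
Why: Steglich esterification of an unhindered alkynoic acid with a primary alcohol.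

Step 7
Reactants: 10 4-methoxybenzyl but-2-ynoate; 3 1-methoxy-2-methyl-3-(trimethylsilyloxy)cyclohexa-1,3-diene
Product: 13 4-methoxybenzyl 4-hydroxy-2-methoxy-3,6-dimethylbenzoate, via bicyclic adduct 11 (not isolated), via aryl silyl ether 12 (not isolated)
Conditions: 3 (2 equiv), mesitylene, sealed tube, 170 °C, 24 h; then 1 M HCl, THF, 0 °C → rt
Reagents that add atoms: none
Why: Alder–Rickert benzannulation (Diels–Alder addition, then retro-Diels–Alder loss of ethene): the unsubstituted diene terminus next to the OSiMe3 carbon bonds to the β-carbon of the ynoate, so ring C should form with OMe ortho and OH para to the ester.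

Step 8
Reactants: 13 4-methoxybenzyl 4-hydroxy-2-methoxy-3,6-dimethylbenzoate; 8 but-2-ynoic acid
Product: 14 4-methoxybenzyl 4-(but-2-ynoyloxy)-2-methoxy-3,6-dimethylbenzoate
Conditions: DCC (1.2 equiv), DMAP (10 mol%), CH2Cl2, 0 °C → rt
Reagents that add atoms: none
Why: Steglich esterification; the acyl carbon carries only a linear sp-carbon neighbour, so the ortho-methyl phenol should be acylated without the hindrance a finished 2,6-disubstituted aroyl group would bring.

Step 9
Reactants: 14 4-methoxybenzyl 4-(but-2-ynoyloxy)-2-methoxy-3,6-dimethylbenzoate; 5 1-methoxy-2,4-dimethyl-3-(trimethylsilyloxy)cyclohexa-1,3-diene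
Product: 17 4-methoxybenzyl 4-[(4-hydroxy-2-methoxy-3,5,6-trimethylbenzoyl)oxy]-2-methoxy-3,6-dimethylbenzoate, via bicyclic adduct 15 (not isolated), via aryl silyl ether 16 (not isolated)
Conditions: 5 (3 equiv), mesitylene, sealed tube, 180 °C, 36 h; then 1 M HCl, THF, 0 °C → rt
Reagents that add atoms: none
Why: The electron-rich diene 5 and the electron-poor alkyne of 14 should combine in a thermal, asynchronous [4+2] cycloaddition to the bicyclo[2.2.2]octa-2,5-diene 15, which at the same temperature loses its CH2–CH2 bridge as ethene by retro-[4+2] cleavage and becomes benzene ring B (16). The closest known reaction type is the Alder–Rickert benzannulation of alkoxy- and silyloxycyclohexa-1,3-dienes with 2-alkynoates, established for resorcylate esters also when the ester partner is already in place. Ring B is closed by intermolecular cycloaddition through the bonds C1–C2 and C5–C6 (ring B numbering) and aromatised by cycloreversion; the two bridgehead centres of 15 are racemic and vanish with the ethene, so no stereocentre has to be controlled. The step needs regioselectivity: the diene terminus next to the OSiMe3 carbon, to which both oxygen donors push electron density, bonds to the electrophilic β-carbon of the ynoate, which places OMe ortho and OSiMe3 para to the ester carbonyl, as 1-methoxy-3-silyloxy dienes do with acrylates. It also needs chemoselectivity, which is secured because 14 holds no free OH that could take up a silyl group or protonate the diene, and no second dienophile. Dilute acid then frees the 4-OH, the only phenol of 17, for the next esterification.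

Step 10
Reactants: 17 4-methoxybenzyl 4-[(4-hydroxy-2-methoxy-3,5,6-trimethylbenzoyl)oxy]-2-methoxy-3,6-dimethylbenzoate; 8 but-2-ynoic acid
Product: 18 4-methoxybenzyl 4-{[4-(but-2-ynoyloxy)-2-methoxy-3,5,6-trimethylbenzoyl]oxy}-2-methoxy-3,6-dimethylbenzoate
Conditions: DCC (1.5 equiv), DMAP (20 mol%), CH2Cl2, 0 °C → rt
Reagents that add atoms: none
Why: Steglich esterification of the phenol between two methyl groups with the smallest possible acyl partner, a linear alkynoyl group; 17 has no other nucleophilic site.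

Step 11
Reactants: 18 4-methoxybenzyl 4-{[4-(but-2-ynoyloxy)-2-methoxy-3,5,6-trimethylbenzoyl]oxy}-2-methoxy-3,6-dimethylbenzoate; 7 2-methyl-1,3-bis(trimethylsilyloxy)cyclohexa-1,3-diene
Product: 21 4-methoxybenzyl 4-({4-[(2,4-dihydroxy-3,6-dimethylbenzoyl)oxy]-2-methoxy-3,5,6-trimethylbenzoyl}oxy)-2-methoxy-3,6-dimethylbenzoate, via bicyclic adduct 19 (not isolated), via bis-silyl ether 20 (not isolated)
Conditions: 7 (3 equiv), mesitylene, sealed tube, 170 °C, 24 h; then 1 M HCl, THF, 0 °C
Reagents that add atoms: none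
Why: Alder–Rickert benzannulation as in step 9: the C–H terminus of the bis-silyloxy diene bonds to the β-carbon of the ynoate, ethene is lost, and both oxygens of ring A emerge as silyl ethers that dilute acid cleaves, so the 2,4-dihydroxy pattern needs no selective deprotection.

Step 12
Reactants: 21 4-methoxybenzyl 4-({4-[(2,4-dihydroxy-3,6-dimethylbenzoyl)oxy]-2-methoxy-3,5,6-trimethylbenzoyl}oxy)-2-methoxy-3,6-dimethylbenzoate
Product: 22 4-({4-[(2,4-dihydroxy-3,6-dimethylbenzoyl)oxy]-2-methoxy-3,5,6-trimethylbenzoyl}oxy)-2-methoxy-3,6-dimethylbenzoic acid (target)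
Conditions: H2 (1 atm), 10% Pd/C, EtOAc, rt
Reagents that add atoms: none
Why: Neutral catalytic hydrogenolysis of the 4-methoxybenzyl ester should leave the two aryl ester links, the methyl ethers and the free phenols untouched; no stereocentre is involved.

**Compound list**
1 | 2-methylcyclohexane-1,3-dione | CC1C(=O)CCCC1=O | starting material
2 | 3-methoxy-2-methylcyclohex-2-en-1-one | COC1=C(C)C(=O)CCC1 | intermediate
3 | 1-methoxy-2-methyl-3-(trimethylsilyloxy)cyclohexa-1,3-diene | COC1=C(C)C(O[Si](C)(C)C)=CCC1 | intermediate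
4 | 3-methoxy-2,6-dimethylcyclohex-2-en-1-one (racemic) | COC1=C(C)C(=O)C(C)CC1 | intermediate
5 | 1-methoxy-2,4-dimethyl-3-(trimethylsilyloxy)cyclohexa-1,3-diene | COC1=C(C)C(O[Si](C)(C)C)=C(C)CC1 | intermediate
6 | 2-methyl-3-(trimethylsilyloxy)cyclohex-2-en-1-one (not isolated) | CC1=C(O[Si](C)(C)C)CCCC1=O | intermediate
7 | 2-methyl-1,3-bis(trimethylsilyloxy)cyclohexa-1,3-diene | CC1=C(O[Si](C)(C)C)CCC=C1O[Si](C)(C)C | intermediate
8 | but-2-ynoic acid | CC#CC(=O)O | starting material
9 | 4-methoxybenzyl alcohol | COc1ccc(CO)cc1 | starting material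
10 | 4-methoxybenzyl but-2-ynoate | CC#CC(=O)OCc1ccc(OC)cc1 | intermediate
11 | 4-methoxybenzyl 1-methoxy-3,6-dimethyl-5-(trimethylsilyloxy)bicyclo[2.2.2]octa-2,5-diene-2-carboxylate (racemic, not isolated) | COC12CCC(C(O[Si](C)(C)C)=C1C)C(C)=C2C(=O)OCc1ccc(OC)cc1 | intermediate
12 | 4-methoxybenzyl 2-methoxy-3,6-dimethyl-4-(trimethylsilyloxy)benzoate (not isolated) | COc1c(C)c(O[Si](C)(C)C)cc(C)c1C(=O)OCc1ccc(OC)cc1 | intermediate
13 | 4-methoxybenzyl 4-hydroxy-2-methoxy-3,6-dimethylbenzoate | COc1c(C)c(O)cc(C)c1C(=O)OCc1ccc(OC)cc1 | intermediate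
14 | 4-methoxybenzyl 4-(but-2-ynoyloxy)-2-methoxy-3,6-dimethylbenzoate | CC#CC(=O)Oc1cc(C)c(C(=O)OCc2ccc(OC)cc2)c(OC)c1C | intermediate
15 | 4-methoxybenzyl 2-methoxy-4-{[1-methoxy-3,4,6-trimethyl-5-(trimethylsilyloxy)bicyclo[2.2.2]octa-2,5-diene-2-carbonyl]oxy}-3,6-dimethylbenzoate (racemic, not isolated) | COC12CCC(C)(C(O[Si](C)(C)C)=C1C)C(C)=C2C(=O)Oc1cc(C)c(C(=O)OCc2ccc(OC)cc2)c(OC)c1C | intermediate
16 | 4-methoxybenzyl 2-methoxy-4-{[2-methoxy-3,5,6-trimethyl-4-(trimethylsilyloxy)benzoyl]oxy}-3,6-dimethylbenzoate (not isolated) | COc1c(C)c(O[Si](C)(C)C)c(C)c(C)c1C(=O)Oc1cc(C)c(C(=O)OCc2ccc(OC)cc2)c(OC)c1C | intermediate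
17 | 4-methoxybenzyl 4-[(4-hydroxy-2-methoxy-3,5,6-trimethylbenzoyl)oxy]-2-methoxy-3,6-dimethylbenzoate | COc1c(C)c(O)c(C)c(C)c1C(=O)Oc1cc(C)c(C(=O)OCc2ccc(OC)cc2)c(OC)c1C | intermediate
18 | 4-methoxybenzyl 4-{[4-(but-2-ynoyloxy)-2-methoxy-3,5,6-trimethylbenzoyl]oxy}-2-methoxy-3,6-dimethylbenzoate | CC#CC(=O)Oc1c(C)c(C)c(C(=O)Oc2cc(C)c(C(=O)OCc3ccc(OC)cc3)c(OC)c2C)c(OC)c1C | intermediate
19 | 3,6-dimethyl-1,5-bis(trimethylsilyloxy)bicyclo[2.2.2]octa-2,5-diene-2-carboxylic ester of the ring B phenol of 17 (racemic, not isolated) | C[Si](C)(C)OC12CCC(C(O[Si](C)(C)C)=C1C)C(C)=C2C(=O)Oc1c(C)c(C)c(C(=O)Oc2cc(C)c(C(=O)OCc3ccc(OC)cc3)c(OC)c2C)c(OC)c1C | intermediate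
20 | 4-methoxybenzyl 4-[(4-{[3,6-dimethyl-2,4-bis(trimethylsilyloxy)benzoyl]oxy}-2-methoxy-3,5,6-trimethylbenzoyl)oxy]-2-methoxy-3,6-dimethylbenzoate (not isolated) | Cc1cc(O[Si](C)(C)C)c(C)c(O[Si](C)(C)C)c1C(=O)Oc1c(C)c(C)c(C(=O)Oc2cc(C)c(C(=O)OCc3ccc(OC)cc3)c(OC)c2C)c(OC)c1C | intermediate
21 | 4-methoxybenzyl 4-({4-[(2,4-dihydroxy-3,6-dimethylbenzoyl)oxy]-2-methoxy-3,5,6-trimethylbenzoyl}oxy)-2-methoxy-3,6-dimethylbenzoate | Cc1cc(O)c(C)c(O)c1C(=O)Oc1c(C)c(C)c(C(=O)Oc2cc(C)c(C(=O)OCc3ccc(OC)cc3)c(OC)c2C)c(OC)c1C | intermediate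
22 | 4-({4-[(2,4-dihydroxy-3,6-dimethylbenzoyl)oxy]-2-methoxy-3,5,6-trimethylbenzoyl}oxy)-2-methoxy-3,6-dimethylbenzoic acid (CNP0425440.0, achiral) | COc1c(C)c(OC(=O)c2c(C)c(C)c(OC(=O)c3c(C)cc(O)c(C)c3O)c(C)c2OC)cc(C)c1C(=O)O | target

**Totals**

Total step count: 12. Longest linear sequence: 8 steps (steps 1, 2, 7, 8, 9, 10, 11, 12).

**Steps most likely to fail**

Step 9. The cycloaddition joins a diene with two fully substituted termini to a β-methyl ynoate and may be slower than the thermal decay of the diene (protodesilylation, hydrogen shifts), or it may lose regiocontrol. The fallback sets out from 14 and installs the C5 methyl group of ring B after ring formation. Cycloaddition of 14 with the less hindered diene 3 under the conditions of step 7 would give the bicyclo[2.2.2]octadiene adduct F1, then after loss of ethene the aryl trimethylsilyl ether F2, and after acid work-up 4-methoxybenzyl 4-[(4-hydroxy-2-methoxy-3,6-dimethylbenzoyl)oxy]-2-methoxy-3,6-dimethylbenzoate F3. Bromination of F3 at the only position ortho to the free phenol (N-bromosuccinimide, MeCN, 0 °C) would give 4-methoxybenzyl 4-[(5-bromo-4-hydroxy-2-methoxy-3,6-dimethylbenzoyl)oxy]-2-methoxy-3,6-dimethylbenzoate F4. Base-free Stille methylation of F4 (SnMe4, Pd(PPh3)4 as the source of zerovalent palladium, DMF, 90 °C) would come back to the route at 17.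

Step 11. On the most advanced material the cycloaddition may be outrun by protodesilylation of the bis-silyl diene, the most heat- and moisture-sensitive of the three, and long heating could lead to silyl or acyl migration in the depside. The fallback sets out from 17 and attaches ring A as a finished, protected aroyl group. Acid A2 would be converted with oxalyl chloride and catalytic DMF into 2,4-bis(benzyloxy)-3,6-dimethylbenzoyl chloride F5. Acylation of 17 with F5 (Et3N, DMAP, CH2Cl2, reflux) would give 4-methoxybenzyl 4-[(4-{[2,4-bis(benzyloxy)-3,6-dimethylbenzoyl]oxy}-2-methoxy-3,5,6-trimethylbenzoyl)oxy]-2-methoxy-3,6-dimethylbenzoate F6. Hydrogenolysis of F6 (H2, 10% Pd/C, EtOAc) would remove both benzyl ethers and the 4-methoxybenzyl ester and come back to the route at 22.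

Step 10. Acyl transfer to the phenol between two methyl groups may be sluggish, so that rearrangement of the O-acylisourea to the N-acylurea and conjugate addition of DMAP to the ynoic acid take over. The fallback sets out from 17 and forms the ester with a ketene, then creates the triple bond. Heating 17 with 2,2,6-trimethyl-4H-1,3-dioxin-4-one (xylene, 140 °C) would trap acetylketene without base and give 4-methoxybenzyl 2-methoxy-4-{[2-methoxy-3,5,6-trimethyl-4-(3-oxobutanoyloxy)benzoyl]oxy}-3,6-dimethylbenzoate F7. Chelation-controlled triflation of F7 (Tf2O, iPr2NEt, LiOSO2CF3, CH2Cl2, −78 °C) would give the (Z)-enol triflate F8. Anti elimination of triflate from F8 (LiN(SiMe3)2, THF, −78 °C) would come back to the route at 18.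

**Further compounds**
F1 | step 9 | 4-methoxybenzyl 2-methoxy-4-{[1-methoxy-3,6-dimethyl-5-(trimethylsilyloxy)bicyclo[2.2.2]octa-2,5-diene-2-carbonyl]oxy}-3,6-dimethylbenzoate (racemic) | COC12CCC(C(O[Si](C)(C)C)=C1C)C(C)=C2C(=O)Oc1cc(C)c(C(=O)OCc2ccc(OC)cc2)c(OC)c1C
F2 | step 9 | 4-methoxybenzyl 2-methoxy-4-{[2-methoxy-3,6-dimethyl-4-(trimethylsilyloxy)benzoyl]oxy}-3,6-dimethylbenzoate | COc1c(C)c(O[Si](C)(C)C)cc(C)c1C(=O)Oc1cc(C)c(C(=O)OCc2ccc(OC)cc2)c(OC)c1C
F3 | step 9 | 4-methoxybenzyl 4-[(4-hydroxy-2-methoxy-3,6-dimethylbenzoyl)oxy]-2-methoxy-3,6-dimethylbenzoate | COc1c(C)c(O)cc(C)c1C(=O)Oc1cc(C)c(C(=O)OCc2ccc(OC)cc2)c(OC)c1C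
F4 | step 9 | 4-methoxybenzyl 4-[(5-bromo-4-hydroxy-2-methoxy-3,6-dimethylbenzoyl)oxy]-2-methoxy-3,6-dimethylbenzoate | COc1c(C)c(O)c(Br)c(C)c1C(=O)Oc1cc(C)c(C(=O)OCc2ccc(OC)cc2)c(OC)c1C
F5 | step 11 | 2,4-bis(benzyloxy)-3,6-dimethylbenzoyl chloride | Cc1cc(OCc2ccccc2)c(C)c(OCc2ccccc2)c1C(=O)Cl
F6 | step 11 | 4-methoxybenzyl 4-[(4-{[2,4-bis(benzyloxy)-3,6-dimethylbenzoyl]oxy}-2-methoxy-3,5,6-trimethylbenzoyl)oxy]-2-methoxy-3,6-dimethylbenzoate | Cc1cc(OCc2ccccc2)c(C)c(OCc2ccccc2)c1C(=O)Oc1c(C)c(C)c(C(=O)Oc2cc(C)c(C(=O)OCc3ccc(OC)cc3)c(OC)c2C)c(OC)c1C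
F7 | step 10 | 4-methoxybenzyl 2-methoxy-4-{[2-methoxy-3,5,6-trimethyl-4-(3-oxobutanoyloxy)benzoyl]oxy}-3,6-dimethylbenzoate | CC(=O)CC(=O)Oc1c(C)c(C)c(C(=O)Oc2cc(C)c(C(=O)OCc3ccc(OC)cc3)c(OC)c2C)c(OC)c1C
F8 | step 10 | 4-methoxybenzyl 2-methoxy-4-{[2-methoxy-3,5,6-trimethyl-4-({(2Z)-3-[(trifluoromethanesulfonyl)oxy]but-2-enoyl}oxy)benzoyl]oxy}-3,6-dimethylbenzoate | C/C(OS(=O)(=O)C(F)(F)F)=C/C(=O)Oc1c(C)c(C)c(C(=O)Oc2cc(C)c(C(=O)OCc3ccc(OC)cc3)c(OC)c2C)c(OC)c1C
A1 | direct plan | methyl 2,4-dihydroxy-3,6-dimethylbenzoate | COC(=O)c1c(C)cc(O)c(C)c1O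
A2 | direct plan | 2,4-bis(benzyloxy)-3,6-dimethylbenzoic acid | OC(=O)c1c(C)cc(OCc2ccccc2)c(C)c1OCc1ccccc1
A3 | direct plan | allyl 4-hydroxy-2-methoxy-3,5,6-trimethylbenzoate | COc1c(C)c(O)c(C)c(C)c1C(=O)OCC=C
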